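**Retrosynthetic overview**
1. The diacetate comes from the 3-oxo-13-ol by axial-selective hydride delivery and double O-acetylation. The ketone comes from the 3β,13-diol, so the C3 carbinol serves as a stereochemical relay and is then reset.
2. Ring A (C4–C5) forms first and ring B (C9–C10) second, in one radical cascade from acyclic (3S,14S)-14,15-epoxygeranyllinalool. Termination installs the 8(17)-methylene.
3. Key step: C12–C13 is made by a stereospecific 1,2-shift of the whole C16 chain from boron to carbon. The boronate is built from a homoallylic boronic ester and lithiated (R)-but-3-en-2-yl carbamate, and the shift sets C13.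
4. C5–C6 is made by an sp3–sp2 Negishi union of a C7 iodo-boronate with a C9 (S)-epoxy vinyl iodide.
5. Both halves come from Zr-catalysed methylalumination of small alkynes made from commercial C2–C6 feedstocks.

Assumption: (R)-but-3-en-2-ol, bromoethene (THF solution), lithium acetylide·EDA and the L-series (ent) Shi ketone are taken as purchasable. Positions are given in labdane numbering.

**Step 1**
Reactants: 1 5-bromo-2-methylpent-2-ene; 2 lithium acetylide–ethylenediamine complex
Product: 3 6-methylhept-5-en-1-yne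
Conditions: DMSO, 0 °C → rt
Reagents that add atoms: none
Why: SN2 alkynylation of an unhindered primary bromide by acetylide in a dipolar aprotic solvent; no stereocentre is formed.

**Step 2**
Reactants: 3 6-methylhept-5-en-1-yne
Product: 5 (1E)-1-iodo-2,6-dimethylhepta-1,5-diene, via alkenyl(dimethyl)alane 4 (not isolated)
Conditions: Me3Al (2 equiv), Cp2ZrCl2 (20 mol %), CH2Cl2, 0 °C → rt; then I2, THF, −30 → 0 °C
Reagents that add atoms: trimethylaluminium C[Al](C)C; iodine II
Why: Negishi Zr-catalysed syn-methylalumination of the terminal alkyne, followed by iodinolysis with retention, gives the E-alkene (≥98 %), and the isolated trisubstituted alkene is inert.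

**Step 3**
Reactants: 5 (1E)-1-iodo-2,6-dimethylhepta-1,5-diene
Product: 6 (3S)-3-[(3E)-4-iodo-3-methylbut-3-en-1-yl]-2,2-dimethyloxirane
Conditions: ent-Shi ketone (30 mol %), Oxone, K2CO3, Bu4NHSO4 (cat.), MeCN/DMM–aq. borate/EDTA buffer (pH 10.5), 0 °C
Reagents that add atoms: potassium peroxymonosulfate (Oxone) [K+].[O-]S(=O)(=O)OO
Why: In this Shi asymmetric epoxidation the electron-rich Me2C=CH alkene reacts far faster than the iodo-alkene, and the spiro transition state of the L-series dioxirane delivers oxygen to the face that gives the (S)-epoxide (ca. 90–94 % ee).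

**Step 4**
Reactants: 7 but-3-yn-1-ol; 8 bromoethene
Product: 10 (3E)-3-methylhexa-3,5-dien-1-ol, via bis(dimethylaluminium) adduct 9 (not isolated)
Conditions: Me3Al (3 equiv), Cp2ZrCl2 (25 mol %), CH2Cl2, 0 °C → rt; then 8, Pd(PPh3)4 (3 mol %), ZnCl2 (0.2 equiv), THF, rt; aqueous work-up
Reagents that add atoms: trimethylaluminium C[Al](C)C
Why: Syn-methylalumination of the aluminium alkoxide, then Pd/Zn co-catalysed Negishi alkenyl–alkenyl coupling with retention, gives the E-diene in one pot.

**Step 5**
Reactants: 10 (3E)-3-methylhexa-3,5-dien-1-ol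
Product: 11 (3E)-6-iodo-4-methylhexa-1,3-diene
Conditions: I2, PPh3, imidazole, CH2Cl2, 0 °C, dark
Reagents that add atoms: iodine II
Why: Appel-type iodination of a primary alcohol under neutral conditions leaves the diene untouched.

**Step 6**
Reactants: 11 (3E)-6-iodo-4-methylhexa-1,3-diene
Product: 12 2-[(3E)-6-iodo-4-methylhex-3-en-1-yl]-4,4,5,5-tetramethyl-1,3,2-dioxaborolane
Conditions: HBpin (1.1 equiv), [Ir(cod)Cl]2 (1.5 mol %), dppe (3 mol %), toluene, rt
Reagents that add atoms: pinacolborane [H]B1OC(C)(C)C(C)(C)O1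
Why: Ir-catalysed anti-Markovnikov 1,2-hydroboration takes place only at the open vinyl terminus of the diene and puts boron on the terminal carbon, so the trisubstituted E-alkene and the primary iodide are kept.

**Step 7**
Reactants: 12 iodo-boronate; 6 (S)-epoxy vinyl iodide
Product: 14 2-[(3E,7E)-10-[(2S)-3,3-dimethyloxiran-2-yl]-4,8-dimethyldeca-3,7-dien-1-yl]-4,4,5,5-tetramethyl-1,3,2-dioxaborolane, via homoallylic zinc iodide 13 (not isolated)
Conditions: Zn dust, LiCl, THF, 30 °C; then 6 (0.9 equiv), PdCl2(dppf) (3 mol %), THF, rt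
Reagents that add atoms: none
Why: LiCl-assisted zinc insertion tolerates the Bpin group, and the Negishi sp3–sp2 coupling proceeds with retention of the E-vinyl geometry under conditions that do not open a trisubstituted epoxide or transmetalate an alkyl-Bpin.

**Step 8**
Reactants: 15 (2R)-but-3-en-2-ol
Product: 16 (2R)-but-3-en-2-yl N,N-diisopropylcarbamate
Conditions: iPr2NCOCl, Et3N, DMAP (cat.), CH2Cl2, reflux
Reagents that add atoms: N,N-diisopropylcarbamoyl chloride CC(C)N(C(C)C)C(Cl)=O
Why: O-Carbamoylation does not touch the C–O stereocentre, so the configuration is retained.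

**Step 9 (key step)**
Reactants: 16 (R)-carbamate; 14 epoxy boronic ester
Product: 20 (3S,6E,10E)-13-[(2S)-3,3-dimethyloxiran-2-yl]-3,7,11-trimethyltrideca-1,6,10-trien-3-ol, via lithiated carbamate 17 (not isolated), via boronate complex 18 (not isolated), via tertiary allylic boronic ester 19 (not isolated)
Conditions: 16 (1.3 equiv), s-BuLi (1.25 equiv), TMEDA, Et2O, −78 °C; add 14, −78 °C, 1 h; warm to rt; then H2O2, aq. NaOH, THF, 0 °C
Reagents that add atoms: hydrogen peroxide OO
Why: In this lithiation–borylation the α-H is removed with retention, boron is taken up at the α-carbon with retention, and on warming C12 with the whole C16 chain undergoes a stereospecific 1,2-shift (1,2-metallate rearrangement) from boron to C13 anti to the leaving carbamate (inversion), so that C–B oxidation with retention gives the (13S)-carbinol, and the epoxide survives because no free organolithium is present.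

**Step 10**
Reactants: 20 (3S,14S)-14,15-epoxygeranyllinalool
Product: 21 (3S,5R,9S,10R,13S)-labda-8(17),14-diene-3,13-diol (3β-OH, 5α-H, 9α-H, 10β-Me)
Conditions: Cp2TiCl2 (10 mol %), Co(II)(salen) (1 mol %), Zn (20 mol %), Et3N·HCl (20 mol %), THF (5 mM), rt
Reagents that add atoms: none
Why: Proposed new method: a bimetallic Ti(III)/Co(II) radical redox-relay cycloisomerisation of an epoxypolyene, reasoned as follows. (i) Cp2Ti(III)Cl opens the epoxide homolytically at the tertiary C4–O bond. (ii) The β-titanoxy radical closes ring A (C4–C5, 6-endo) and then ring B (C10–C9, 6-endo) through an all-chair array with the bulky OTi group equatorial, so the (S)-C3 centre and the E-alkenes dictate 5α-H, 10β-Me and 9α-H. (iii) The hindered tertiary C8 radical, which Ti(III) captures only slowly, meets the persistent Co(II) metalloradical, which abstracts the most accessible β-hydrogen (C17–H) and gives the exocyclic 8(17)-alkene. (iv) Co(III)–H then hands H+/e− back to the Ti(IV) alkoxide, which frees the 3β-OH and regenerates both catalysts without a stoichiometric metal. (v) With 1 mol % Co at 5 mM, bimolecular H-abstraction should be slower than either ring closure. The closest known reaction types are the Ti/Co-catalysed isomerisation of epoxides to allylic alcohols and the Mn-driven titanocene(III) cyclisation of epoxypolyprenes.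

**Step 11**
Reactants: 21 3β,13-diol
Product: 22 (5R,9S,10R,13S)-13-hydroxylabda-8(17),14-dien-3-one
Conditions: Dess–Martin periodinane (1.2 equiv), CH2Cl2, 0 °C → rt
Reagents that add atoms: none
Why: Dess–Martin oxidation takes only the secondary alcohol, and unlike Cr(VI) it does not transpose the tertiary allylic alcohol, while C5 (not α to the ketone), C9, C10 and C13 are untouched.

**Step 12**
Reactants: 22 3-oxo-13-ol
Product: 24 (3R,5R,9S,10R,13S)-labda-8(17),14-diene-3,13-diyl diacetate (target; 3α-OAc), via dilithium 3α,13-dialkoxide 23 (not isolated)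
Conditions: L-Selectride (2.5 equiv), THF, −78 °C; then Ac2O (6 equiv), DMAP (cat.), −78 °C → rt
Reagents that add atoms: acetic anhydride CC(=O)OC(C)=O
Why: The bulky trialkylborohydride attacks the 4,4-dimethyl-3-ketone along the equatorial trajectory and gives the axial 3α-alkoxide (as with 3-oxo-triterpenoids), and the two lithium alkoxides, including the otherwise sluggish tertiary one, are O-acetylated in the same flask without touching any C–O stereocentre.

**Compound list**
1 | 5-bromo-2-methylpent-2-ene | CC(C)=CCCBr | starting material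
2 | lithium acetylide–ethylenediamine complex | [Li]C#C.NCCN | starting material
3 | 6-methylhept-5-en-1-yne | CC(C)=CCCC#C | intermediate
4 | [(1E)-2,6-dimethylhepta-1,5-dien-1-yl]dimethylalane (not isolated) | CC(C)=CCC/C(C)=C/[Al](C)C | intermediate
5 | (1E)-1-iodo-2,6-dimethylhepta-1,5-diene | CC(C)=CCC/C(C)=C/I | intermediate
6 | (3S)-3-[(3E)-4-iodo-3-methylbut-3-en-1-yl]-2,2-dimethyloxirane | CC1(C)O[C@H]1CC/C(C)=C/I | intermediate
7 | but-3-yn-1-ol | C#CCCO | starting material
8 | bromoethene (vinyl bromide) | C=CBr | starting material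
9 | dimethylaluminium (3E)-4-(dimethylalumanyl)-3-methylbut-3-en-1-olate (not isolated) | C[Al](C)OCC/C(C)=C/[Al](C)C | intermediate
10 | (3E)-3-methylhexa-3,5-dien-1-ol | OCC/C(C)=C/C=C | intermediate
11 | (3E)-6-iodo-4-methylhexa-1,3-diene | ICC/C(C)=C/C=C | intermediate
12 | 2-[(3E)-6-iodo-4-methylhex-3-en-1-yl]-4,4,5,5-tetramethyl-1,3,2-dioxaborolane | ICC/C(C)=C/CCB1OC(C)(C)C(C)(C)O1 | intermediate
13 | [(3E)-3-methyl-6-(pinacolatoboryl)hex-3-en-1-yl]zinc iodide (not isolated) | I[Zn]CC/C(C)=C/CCB1OC(C)(C)C(C)(C)O1 | intermediate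
14 | 2-[(3E,7E)-10-[(2S)-3,3-dimethyloxiran-2-yl]-4,8-dimethyldeca-3,7-dien-1-yl]-4,4,5,5-tetramethyl-1,3,2-dioxaborolane | CC1(C)O[C@H]1CC/C(C)=C/CC/C(C)=C/CCB2OC(C)(C)C(C)(C)O2 | intermediate
15 | (2R)-but-3-en-2-ol | C=C[C@@H](C)O | starting material
16 | (2R)-but-3-en-2-yl N,N-diisopropylcarbamate | C=C[C@@H](C)OC(=O)N(C(C)C)C(C)C | intermediate
17 | (R)-2-lithiobut-3-en-2-yl N,N-diisopropylcarbamate (not isolated) | C=C[C@@]([Li])(C)OC(=O)N(C(C)C)C(C)C | intermediate
18 | lithium boronate complex of 14 with 17, (R) at the carbamate carbon (not isolated) | [Li+].C=C[C@@]([B-]1(CC/C=C(\C)CC/C=C(\C)CC[C@@H]2OC2(C)C)OC(C)(C)C(C)(C)O1)(C)OC(=O)N(C(C)C)C(C)C | intermediate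
19 | tertiary allylic pinacol boronic ester, (R) at C13, (14S)-epoxide (not isolated) | C=C[C@](B1OC(C)(C)C(C)(C)O1)(C)CC/C=C(\C)CC/C=C(\C)CC[C@@H]2OC2(C)C | intermediate
20 | (3S,6E,10E)-13-[(2S)-3,3-dimethyloxiran-2-yl]-3,7,11-trimethyltrideca-1,6,10-trien-3-ol | C=C[C@](C)(CC/C=C(\C)CC/C=C(\C)CC[C@@H]1OC1(C)C)O | intermediate
21 | (3S,5R,9S,10R,13S)-labda-8(17),14-diene-3,13-diol | C=C[C@](C)(CC[C@H]1C(=C)CC[C@H]2C(C)(C)[C@@H](O)CC[C@]12C)O | intermediate
22 | (5R,9S,10R,13S)-13-hydroxylabda-8(17),14-dien-3-one | C=C[C@](C)(CC[C@H]1C(=C)CC[C@H]2C(C)(C)C(=O)CC[C@]12C)O | intermediate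
23 | dilithium (3R,5R,9S,10R,13S)-labda-8(17),14-diene-3,13-diolate (not isolated) | [Li+].[Li+].C=C[C@](C)(CC[C@H]1C(=C)CC[C@H]2C(C)(C)[C@H]([O-])CC[C@]12C)[O-] | intermediate
24 | (3R,5R,9S,10R,13S)-labda-8(17),14-diene-3,13-diyl diacetate | C=C[C@](C)(CC[C@H]1C(=C)CC[C@H]2C(C)(C)[C@H](OC(C)=O)CC[C@]12C)OC(C)=O | target

**Total step count:** 12. **Longest linear sequence:** 8 (steps 1-2-3-7-9-10-11-12, or equally 4-5-6-7-9-10-11-12).

**Three steps most likely to fail**

Step 10 (the proposed new method).
- Risks: Co(II) may abstract hydrogen too early, at the C4 or C10 radical, which would give the acyclic allylic alcohol or a monocycle. Co–H may also re-add to the 8(17)-alkene and isomerise it into the ring.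
- Fallback: it sets out from 20 and comes back at 21, and it drops bimetallic redox-neutral catalysis for the established reductive titanocene(III) cyclisation of epoxypolyprenes. The conditions are Cp2TiCl2 (20 mol %), Mn dust, Me3SiCl and 2,4,6-collidine in THF at rt. There a second Ti(III) traps the C8 radical and β-hydride elimination gives the exocyclic alkene. The product is the 3-O-trimethylsilyl ether F1, which a separate TBAF treatment converts into 21.

Step 9.
- Risks: γ- instead of α-borylation, partial racemisation of the 1-methylallyl lithium, or attack on the epoxide.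
- Fallback: it sets out from 14 and comes back at 20, and it replaces the chiral carbenoid by catalyst-controlled epoxidation. (Z)-3-Iodobut-2-en-1-ol is dilithiated with t-BuLi and added to 14. I2/NaOMe (Zweifel olefination with inversion of alkene geometry) then gives (14S)-14,15-epoxygeranylgeraniol F2. Sharpless epoxidation with L-(+)-DET, Ti(OiPr)4 and t-BuOOH gives the (2S,3S)-2,3-epoxy alcohol F3. I2/PPh3/imidazole gives the epoxy iodide F4. Zinc dust in warm ethanol then opens it reductively to the (13S)-tertiary allylic alcohol 20.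

Step 6.
- Risks: 1,4-hydroboration to an allylboronate, or interference of the C–I bond with Ir(I).
- Fallback: it sets out from 11 (with 6) and comes back at 14, and it brings boron in only after the fragment union and without a catalyst. Zn/LiCl turns 11 into the dienylzinc iodide F5, and Negishi coupling with 6 gives the epoxy tetraene F6. 9-BBN then adds to the vinyl terminus to give the B-alkyl-9-BBN F7. NaOH/H2O2 gives the epoxy homofarnesol F8, and I2/PPh3/imidazole gives the iodide F9. Cu-catalysed borylation (CuI, PPh3, LiOMe, B2pin2, DMF) delivers 14.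

**Further compounds**
F1 | step 10 | (3S,5R,9S,10R,13S)-3-(trimethylsilyloxy)labda-8(17),14-dien-13-ol | C=C[C@](C)(CC[C@H]1C(=C)CC[C@H]2C(C)(C)[C@@H](O[Si](C)(C)C)CC[C@]12C)O
F2 | step 9 | (2E,6E,10E)-13-[(2S)-3,3-dimethyloxiran-2-yl]-3,7,11-trimethyltrideca-2,6,10-trien-1-ol | CC1(C)O[C@H]1CC/C(C)=C/CC/C(C)=C/CC/C(C)=C/CO
F3 | step 9 | [(2S,3S)-3-{(3E,7E)-10-[(2S)-3,3-dimethyloxiran-2-yl]-4,8-dimethyldeca-3,7-dien-1-yl}-3-methyloxiran-2-yl]methanol | CC1(C)O[C@H]1CC/C(C)=C/CC/C(C)=C/CC[C@]2(C)O[C@H]2CO
F4 | step 9 | (2R,3S)-3-{(3E,7E)-10-[(2S)-3,3-dimethyloxiran-2-yl]-4,8-dimethyldeca-3,7-dien-1-yl}-2-(iodomethyl)-3-methyloxirane | CC1(C)O[C@H]1CC/C(C)=C/CC/C(C)=C/CC[C@]2(C)O[C@H]2CI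
F5 | step 6 | [(3E)-3-methylhexa-3,5-dien-1-yl]zinc iodide | I[Zn]CC/C(C)=C/C=C
F6 | step 6 | (3S)-3-[(3E,7E)-3,7-dimethyldeca-3,7,9-trien-1-yl]-2,2-dimethyloxirane | CC1(C)O[C@H]1CC/C(C)=C/CC/C(C)=C/C=C
F7 | step 6 | 9-[(3E,7E)-10-[(2S)-3,3-dimethyloxiran-2-yl]-4,8-dimethyldeca-3,7-dien-1-yl]-9-borabicyclo[3.3.1]nonane | CC1(C)O[C@H]1CC/C(C)=C/CC/C(C)=C/CCB2C3CCCC2CCC3
F8 | step 6 | (3E,7E)-10-[(2S)-3,3-dimethyloxiran-2-yl]-4,8-dimethyldeca-3,7-dien-1-ol | CC1(C)O[C@H]1CC/C(C)=C/CC/C(C)=C/CCO
F9 | step 6 | (3S)-3-[(3E,7E)-10-iodo-3,7-dimethyldeca-3,7-dien-1-yl]-2,2-dimethyloxirane | CC1(C)O[C@H]1CC/C(C)=C/CC/C(C)=C/CCI
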